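**Plan**

1. Numbering: decalin C1–C10 (C1 CHBr, C4 and C5 carbinols, C7 carbinol bearing ring C, C10 C–Me; ring A = C1–C5 + C10, ring B = C5–C10), cyclopentane ring C = C11–C15 (C11 C–Me, C12 CHOH, C14 CHBr, C15 CMe2); α is the decalin face opposite the C10 methyl.
2. Cuts, last to first: C14–Br and the C12 carbinol (back to a cyclopentenone), C11–CH3 and C7–C11 (aldol of a 4,4-dimethylcyclopentenone enolate with a C7 ketone), the C4/C5 diol (α-epoxide of a C4=C5 alkene), C4=C5 (ring-closing metathesis), and finally C9–C10 together with C1–Br.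
3. Enabling feature: bromine on C1, the quaternary C10 and the oxygenated C5 are contiguous at the ring A/ring B junction; this is the pattern left when Br+ adds to C1 of a C1=C10 alkene and ring carbon C9 shifts from carbinol C5 to C10, so ring B can grow out of a 1-alkenylcyclopentanol.
4. Forward order: ring B by that bromonium-triggered ring expansion, ring A by metathesis and epoxide hydrolysis, ring C joined last as a preformed cyclopentenone, then C-methylation, hydrobromination and reduction.
5. Stereochemistry: C5 of the cyclopentanol from addition anti to a chiral-pool silyloxy group (oxidised away later); C1 and C10 by anti addition across the (Z)-alkene; C4 and C5 by directed α-epoxidation and diaxial opening; C7 by equatorial attack; C11, C14 and C12 by substrate control from the C7 carbinol and the C11 centre.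

Key step: step 6

Remark: the hydroxyl-bearing carbon of the starting cyclopentenone becomes C7; it serves only to control C5 and to direct the epoxidation, and its configuration is erased in step 13.

**Route**

Step 1
Reactants: 1 5-(trimethylsilyl)pent-4-yn-1-ol
Product: 2 5-(trimethylsilyl)pent-4-ynal
Conditions: Dess–Martin periodinane, NaHCO3, CH2Cl2, 0 °C to rt
Reagents that add atoms: none
Why: Dess–Martin oxidation of a primary alcohol stops at the aldehyde and leaves the silylalkyne untouched.

Step 2
Reactants: 2 5-(trimethylsilyl)pent-4-ynal; 3 ethyltriphenylphosphonium bromide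
Product: 7 [(5Z)-6-iodohept-5-en-1-yn-1-yl]trimethylsilane, via ethylidene ylide 4 (not isolated), via iodoethylphosphonium iodide 5 (not isolated), via iodoethylidene ylide 6 (not isolated)
Conditions: 3, n-BuLi, THF, 0 °C; I2, −78 °C; NaHMDS, −20 °C; then 2, −78 °C to rt
Reagents that add atoms: iodine, II
Why: Wittig olefination with the α-iodo ylide (made by iodination and re-deprotonation of the ethylidene ylide) is known to give (Z)-2-iodoalk-2-enes from aliphatic aldehydes, which places iodine cis to the C2 methylene as the later C5–C10 bond requires.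

Step 3
Reactants: 8 (4R)-4-[(tert-butyldimethylsilyl)oxy]cyclopent-2-en-1-one
Product: 9 (3S)-3-[(tert-butyldimethylsilyl)oxy]cyclopentan-1-one
Conditions: H2 (1 atm), Pd/C, EtOAc, rt
Reagents that add atoms: none
Why: catalytic hydrogenation saturates the conjugated alkene without touching the silyl ether or the stereocentre, whose descriptor changes from R to S only because the ring-carbon priorities change.

Step 4
Reactants: 7 [(5Z)-6-iodohept-5-en-1-yn-1-yl]trimethylsilane; 9 (3S)-3-[(tert-butyldimethylsilyl)oxy]cyclopentan-1-one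
Product: 11 (1R,3S)-3-[(tert-butyldimethylsilyl)oxy]-1-[(2Z)-7-(trimethylsilyl)hept-2-en-6-yn-2-yl]cyclopentan-1-ol, via alkenyllithium 10 (not isolated)
Conditions: 7, t-BuLi (2 equiv), Et2O, −78 °C; CeCl3, THF, −78 °C; then 9, −78 °C
Reagents that add atoms: none
Why: iodine–lithium exchange keeps the alkene geometry and the derived organocerium reagent adds 1,2 to the enolisable ketone, expected mainly on the face anti to the silyloxy group, which sets C5 (the minor C5 epimer is to be removed by chromatography).

Step 5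
Reactants: 11 (1R,3S)-3-[(tert-butyldimethylsilyl)oxy]-1-[(2Z)-7-(trimethylsilyl)hept-2-en-6-yn-2-yl]cyclopentan-1-ol
Product: 12 (1R,3S)-3-[(tert-butyldimethylsilyl)oxy]-1-[(2Z)-hept-2-en-6-yn-2-yl]cyclopentan-1-ol
Conditions: K2CO3, MeOH, rt
Reagents that add atoms: none
Why: base-mediated protodesilylation cleaves the alkynyl C–Si bond while the alkyl silyl ether and the tertiary allylic alcohol are stable.

Step 6
Reactants: 12 (1R,3S)-3-[(tert-butyldimethylsilyl)oxy]-1-[(2Z)-hept-2-en-6-yn-2-yl]cyclopentan-1-ol
Product: 13 (2R,5S)-2-[(1R)-1-bromopent-4-yn-1-yl]-5-[(tert-butyldimethylsilyl)oxy]-2-methylcyclohexan-1-one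
Conditions: N-bromosuccinimide, propylene oxide, i-PrOH, −78 °C to −20 °C
Reagents that add atoms: N-bromosuccinimide, O=C1CCC(=O)N1Br
Why: NBS transfers Br+ to C1 of the electron-rich trisubstituted alkene and, as positive charge builds at C10, the antiperiplanar ring bond C5–C9 shifts to C10 while the carbinol becomes the C5 ketone, which is the halonium-induced semipinacol ring expansion known for 1-alkenylcycloalkanols. Ring B is closed not by a cyclisation but by this suprafacial 1,2-alkyl shift, a five- to six-membered ring expansion that forms C9–C10. C1 and C10 arise together by anti addition of bromine and C9 across the (Z)-alkene, which fixes their relative configuration, and their absolute configuration is relayed from C5 because allylic strain holds the hydroxyl in the alkene plane so that C9 and C6 lie on opposite faces. The step needs C9 rather than C6 to migrate, which the silyloxy group on C7 should secure by inductively deactivating and crowding C6, and it needs Br+ to attack only the alkene, which holds because a terminal alkyne does not react with NBS without a silver salt. Bromine ends on C1 because the tertiary C10 carries the charge, so the neopentyl secondary C–Br bond is made by addition and not by substitution, and propylene oxide scavenges any HBr.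

Step 7
Reactants: 13 (2R,5S)-2-[(1R)-1-bromopent-4-yn-1-yl]-5-[(tert-butyldimethylsilyl)oxy]-2-methylcyclohexan-1-one
Product: 14 (2R,5S)-2-[(1R)-1-bromo-4-oxopentyl]-5-[(tert-butyldimethylsilyl)oxy]-2-methylcyclohexan-1-one
Conditions: (Ph3P)AuNTf2 (cat.), 1,4-dioxane/H2O, 60 °C
Reagents that add atoms: water, O
Why: gold-catalysed Markovnikov hydration of a terminal alkyne gives the methyl ketone under near-neutral conditions that the β-silyloxy ketone and the secondary bromide tolerate.

Step 8
Reactants: 14 (2R,5S)-2-[(1R)-1-bromo-4-oxopentyl]-5-[(tert-butyldimethylsilyl)oxy]-2-methylcyclohexan-1-one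
Product: 15 {[(1S,4R)-4-[(1R)-1-bromo-4-methylpent-4-en-1-yl]-4-methyl-3-methylidenecyclohexyl]oxy}(tert-butyl)dimethylsilane
Conditions: Cp2TiMe2 (excess), toluene, 75 °C, dark
Reagents that add atoms: dimethyltitanocene, C[Ti](C)(C1C=CC=C1)C1C=CC=C1
Why: carbonyl methylenation by the non-basic titanium methylidene generated thermally from Cp2TiMe2 converts both the methyl ketone and the hindered C5 ketone without β-elimination of the silyloxy group or of HBr.

Step 9
Reactants: 15 {[(1S,4R)-4-[(1R)-1-bromo-4-methylpent-4-en-1-yl]-4-methyl-3-methylidenecyclohexyl]oxy}(tert-butyl)dimethylsilane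
Product: 16 {[(2S,4aR,5R)-5-bromo-4a,8-dimethyl-1,2,3,4,4a,5,6,7-octahydronaphthalen-2-yl]oxy}(tert-butyl)dimethylsilane
Conditions: second-generation Hoveyda–Grubbs catalyst (10 mol %), toluene, 100 °C, argon sparge
Reagents that add atoms: none
Why: ring-closing metathesis of the two 1,1-disubstituted alkenes closes the six-membered ring A as the tetrasubstituted C4=C5 alkene with loss of ethene, helped by the quaternary C10 in the tether.

Step 10
Reactants: 16 {[(2S,4aR,5R)-5-bromo-4a,8-dimethyl-1,2,3,4,4a,5,6,7-octahydronaphthalen-2-yl]oxy}(tert-butyl)dimethylsilane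
Product: 17 (2S,4aR,5R)-5-bromo-4a,8-dimethyl-1,2,3,4,4a,5,6,7-octahydronaphthalen-2-ol
Conditions: HF·pyridine, THF, 0 °C to rt
Reagents that add atoms: none
Why: acidic fluoride desilylation frees the C7 hydroxyl without the E2 loss of the C1 bromide that a basic fluoride source could cause.

Step 11
Reactants: 17 (2S,4aR,5R)-5-bromo-4a,8-dimethyl-1,2,3,4,4a,5,6,7-octahydronaphthalen-2-ol
Product: 18 1β-bromo-4α,5α-epoxy-4,10β-dimethyldecalin-7α-ol
Conditions: VO(acac)2 (cat.), t-BuOOH, CH2Cl2, 0 °C to rt
Reagents that add atoms: tert-butyl hydroperoxide, CC(C)(C)OO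
Why: vanadium-catalysed epoxidation directed by the homoallylic 7α-hydroxyl delivers oxygen to the α face of the C4=C5 alkene, which is also the face away from the C10 methyl, and so sets the epoxide carbons C4 and C5.

Step 12
Reactants: 18 1β-bromo-4α,5α-epoxy-4,10β-dimethyldecalin-7α-ol
Product: 19 1β-bromo-4α,10β-dimethyl-trans-decalin-4β,5α,7α-triol
Conditions: HClO4 (cat.), THF/H2O, 0 °C to rt
Reagents that add atoms: water, O
Why: acid-catalysed epoxide hydrolysis follows the Fürst–Plattner rule, water attacking C4 from the β face with inversion while C5 keeps its α oxygen, so the trans-diaxial 4β,5α-diol results.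

Step 13
Reactants: 19 1β-bromo-4α,10β-dimethyl-trans-decalin-4β,5α,7α-triol
Product: 20 1β-bromo-4β,5α-dihydroxy-4α,10β-dimethyl-trans-decalin-7-one
Conditions: Dess–Martin periodinane, NaHCO3, CH2Cl2, 0 °C
Reagents that add atoms: none
Why: Dess–Martin oxidation converts the only secondary alcohol into the C7 ketone under buffered conditions that leave the tertiary diol alone and should not dehydrate the β-hydroxy ketone.

Step 14
Reactants: 20 1β-bromo-4β,5α-dihydroxy-4α,10β-dimethyl-trans-decalin-7-one; 21 4,4-dimethylcyclopent-2-en-1-one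
Product: 23 5-(1β-bromo-4β,5α,7α-trihydroxy-4α,10β-dimethyl-trans-decalin-7β-yl)-4,4-dimethylcyclopent-2-en-1-one (C11 epimers), via lithium dienolate 22 (not isolated)
Conditions: 21, LDA, THF, −78 °C; then 20 (enolate in excess), −78 °C; AcOH quench at −78 °C
Reagents that add atoms: none
Why: kinetic deprotonation of the enone at its only enolisable α′ position gives the cross-conjugated lithium dienolate, whose aldol addition to the C7 ketone should occur by equatorial attack because the axial 5α oxygen blocks the α face, setting the 7α-hydroxyl (the first equivalents of enolate deprotonate the diol, and the C11 epimers converge in step 15).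

Step 15
Reactants: 23 5-(1β-bromo-4β,5α,7α-trihydroxy-4α,10β-dimethyl-trans-decalin-7β-yl)-4,4-dimethylcyclopent-2-en-1-one
Product: 25 5-(1β-bromo-4β,5α,7α-trihydroxy-4α,10β-dimethyl-trans-decalin-7β-yl)-4,4,5-trimethylcyclopent-2-en-1-one with the target configuration at C11, via tetralithium dienolate 24 (not isolated)
Conditions: LDA (5 equiv), THF/DMPU, −78 °C to −45 °C; MeI, −78 °C to −30 °C
Reagents that add atoms: iodomethane, CI
Why: C-alkylation of the chelated aldolate dienolate (dianion alkylation of a β-hydroxy ketone) makes C11 quaternary, and methyl is expected to enter from the C8 side of the planar lithium chelate between the C7 and C12 oxygens because the C6 side carries the quaternary C5 and its lithium-bound 5α-alkoxide, which gives the target C11 configuration.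

Step 16
Reactants: 25 5-(1β-bromo-4β,5α,7α-trihydroxy-4α,10β-dimethyl-trans-decalin-7β-yl)-4,4,5-trimethylcyclopent-2-en-1-one
Product: 26 3-bromo-5-(1β-bromo-4β,5α,7α-trihydroxy-4α,10β-dimethyl-trans-decalin-7β-yl)-4,4,5-trimethylcyclopentan-1-one, bromine on C14 cis to the decalin substituent on C11
Conditions: HBr (g), CH2Cl2, −40 °C to −10 °C; crude product used directly
Reagents that add atoms: hydrogen bromide, Br
Why: conjugate hydrobromination of the cyclopentenone is reversible, so C14 should settle as the epimer with bromine trans to the pseudo-axial C11 methyl and cis to the carbinol substituent, and the second neopentyl C–Br bond again arises by addition.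

Step 17
Reactants: 26 3-bromo-5-(1β-bromo-4β,5α,7α-trihydroxy-4α,10β-dimethyl-trans-decalin-7β-yl)-4,4,5-trimethylcyclopentan-1-one
Product: 27 CNP0390567.2, 4-bromo-7-(3-bromo-5-hydroxy-1,2,2-trimethylcyclopentyl)-1,4a-dimethyldecahydronaphthalene-1,7,8a-triol with the configuration of the target SMILES
Conditions: Zn(BH4)2, Et2O, −40 °C; aqueous NH4Cl
Reagents that add atoms: none
Why: chelation-assisted ketone reduction with Zn(BH4)2 should deliver hydride to C12 from the face of the C11 methyl, anti to the bulky C7 carbinol whose ring carbons shield the other face, giving the C12 hydroxyl cis to C7 and to the C14 bromine without base-induced loss of HBr.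

**Compound list**

1 | 5-(trimethylsilyl)pent-4-yn-1-ol | OCCCC#C[Si](C)(C)C | starting material
2 | 5-(trimethylsilyl)pent-4-ynal | O=CCCC#C[Si](C)(C)C | intermediate
3 | ethyltriphenylphosphonium bromide | CC[P+](c1ccccc1)(c1ccccc1)c1ccccc1.[Br-] | starting material
4 | ethylidene(triphenyl)phosphorane | CC=P(c1ccccc1)(c1ccccc1)c1ccccc1 | intermediate
5 | (1-iodoethyl)triphenylphosphonium iodide | CC(I)[P+](c1ccccc1)(c1ccccc1)c1ccccc1.[I-] | intermediate
6 | (1-iodoethylidene)triphenylphosphorane | CC(I)=P(c1ccccc1)(c1ccccc1)c1ccccc1 | intermediate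
7 | [(5Z)-6-iodohept-5-en-1-yn-1-yl]trimethylsilane | I/C(C)=C\CCC#C[Si](C)(C)C | intermediate
8 | (4R)-4-[(tert-butyldimethylsilyl)oxy]cyclopent-2-en-1-one | O=C1C[C@@H](O[Si](C)(C)C(C)(C)C)C=C1 | starting material
9 | (3S)-3-[(tert-butyldimethylsilyl)oxy]cyclopentan-1-one | O=C1C[C@@H](O[Si](C)(C)C(C)(C)C)CC1 | intermediate
10 | [(2E)-7-(trimethylsilyl)hept-2-en-6-yn-2-yl]lithium | [Li]/C(C)=C\CCC#C[Si](C)(C)C | intermediate
11 | (1R,3S)-3-[(tert-butyldimethylsilyl)oxy]-1-[(2Z)-7-(trimethylsilyl)hept-2-en-6-yn-2-yl]cyclopentan-1-ol | O[C@]1(C[C@@H](O[Si](C)(C)C(C)(C)C)CC1)/C(C)=C\CCC#C[Si](C)(C)C | intermediate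
12 | (1R,3S)-3-[(tert-butyldimethylsilyl)oxy]-1-[(2Z)-hept-2-en-6-yn-2-yl]cyclopentan-1-ol | O[C@]1(C[C@@H](O[Si](C)(C)C(C)(C)C)CC1)/C(C)=C\CCC#C | intermediate
13 | (2R,5S)-2-[(1R)-1-bromopent-4-yn-1-yl]-5-[(tert-butyldimethylsilyl)oxy]-2-methylcyclohexan-1-one | O=C1C[C@@H](O[Si](C)(C)C(C)(C)C)CC[C@@]1(C)[C@H](Br)CCC#C | intermediate
14 | (2R,5S)-2-[(1R)-1-bromo-4-oxopentyl]-5-[(tert-butyldimethylsilyl)oxy]-2-methylcyclohexan-1-one | O=C1C[C@@H](O[Si](C)(C)C(C)(C)C)CC[C@@]1(C)[C@H](Br)CCC(C)=O | intermediate
15 | {[(1S,4R)-4-[(1R)-1-bromo-4-methylpent-4-en-1-yl]-4-methyl-3-methylidenecyclohexyl]oxy}(tert-butyl)dimethylsilane | C=C1C[C@@H](O[Si](C)(C)C(C)(C)C)CC[C@@]1(C)[C@H](Br)CCC(C)=C | intermediate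
16 | {[(2S,4aR,5R)-5-bromo-4a,8-dimethyl-1,2,3,4,4a,5,6,7-octahydronaphthalen-2-yl]oxy}(tert-butyl)dimethylsilane | CC1=C2C[C@@H](O[Si](C)(C)C(C)(C)C)CC[C@@]2(C)[C@H](Br)CC1 | intermediate
17 | (2S,4aR,5R)-5-bromo-4a,8-dimethyl-1,2,3,4,4a,5,6,7-octahydronaphthalen-2-ol | CC1=C2C[C@@H](O)CC[C@@]2(C)[C@H](Br)CC1 | intermediate
18 | 1β-bromo-4α,5α-epoxy-4,10β-dimethyldecalin-7α-ol | C[C@@]12CC[C@@H](Br)[C@]3(C)CC[C@H](O)C[C@@]13O2 | intermediate
19 | 1β-bromo-4α,10β-dimethyl-trans-decalin-4β,5α,7α-triol | O[C@H]1CC[C@@]2(C)[C@H](Br)CC[C@](C)(O)[C@]2(O)C1 | intermediate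
20 | 1β-bromo-4β,5α-dihydroxy-4α,10β-dimethyl-trans-decalin-7-one | O=C1CC[C@@]2(C)[C@H](Br)CC[C@](C)(O)[C@]2(O)C1 | intermediate
21 | 4,4-dimethylcyclopent-2-en-1-one | CC1(C)C=CC(=O)C1 | starting material
22 | lithium 5,5-dimethylcyclopenta-1,3-dien-1-olate | CC1(C)C=CC(O[Li])=C1 | intermediate
23 | 5-(1β-bromo-4β,5α,7α-trihydroxy-4α,10β-dimethyl-trans-decalin-7β-yl)-4,4-dimethylcyclopent-2-en-1-one (C11 epimers) | CC1(C)C=CC(=O)C1[C@]1(O)CC[C@@]2(C)[C@H](Br)CC[C@](C)(O)[C@]2(O)C1 | intermediate
24 | tetralithium trialkoxide dienolate of 23 | CC1(C)C=CC(O[Li])=C1[C@]1(O[Li])CC[C@@]2(C)[C@H](Br)CC[C@](C)(O[Li])[C@]2(O[Li])C1 | intermediate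
25 | 5-(1β-bromo-4β,5α,7α-trihydroxy-4α,10β-dimethyl-trans-decalin-7β-yl)-4,4,5-trimethylcyclopent-2-en-1-one, target configuration at C11 | CC1(C)C=CC(=O)[C@@]1(C)[C@]1(O)CC[C@@]2(C)[C@H](Br)CC[C@](C)(O)[C@]2(O)C1 | intermediate
26 | 3-bromo-5-(1β-bromo-4β,5α,7α-trihydroxy-4α,10β-dimethyl-trans-decalin-7β-yl)-4,4,5-trimethylcyclopentan-1-one, C14 bromine cis to the decalin | CC1(C)[C@@H](Br)CC(=O)[C@@]1(C)[C@]1(O)CC[C@@]2(C)[C@H](Br)CC[C@](C)(O)[C@]2(O)C1 | intermediate
27 | CNP0390567.2, 4-bromo-7-(3-bromo-5-hydroxy-1,2,2-trimethylcyclopentyl)-1,4a-dimethyldecahydronaphthalene-1,7,8a-triol (1β-Br, 4β-OH, 5α-OH, 7α-OH, 10β-Me; ring C hydroxyl, bromine and decalin cis, C11 methyl trans) | CC1(C)[C@@H](Br)C[C@@H](O)[C@@]1(C)[C@]1(O)CC[C@@]2(C)[C@H](Br)CC[C@](C)(O)[C@]2(O)C1 | target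

**Count**

Total step count: 17. Longest linear sequence: 16 steps (from 1 through steps 1, 2 and 4 to 17; step 3 is a one-step side branch).

**Steps most likely to fail**

Step 15. Enolisation of the hindered C11–H may be slower than retro-aldol cleavage of the crowded C7–C11 bond, and facial discrimination at C11 rests on a chelate model only. The fallback sets C11 by chirality transfer; it sets out from 20 and returns at 25. Lipase-catalysed acetylation of the R enantiomer of commercial racemic 4-methylpent-3-en-2-ol leaves (S)-4-methylpent-3-en-2-ol F1, which is acylated to (S)-4-methylpent-3-en-2-yl propanoate F2. Aldol addition of the lithium enolate of F2 to 20 gives the β-hydroxy ester F3. Deprotonation with LDA forms the alkoxide-chelated enolate, and silylation with Me3SiCl followed by warming brings about an Ireland–Claisen rearrangement. The chair with the carbinol methyl equatorial forms C11–C15 and gives the acid F4, with C11 fixed by the ester stereocentre and independent of C7. Methyllithium converts F4 into the methyl ketone F5, ozonolysis of the propenyl group gives the keto aldehyde F6, and intramolecular aldol condensation closes ring C to 25.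

Step 9. Ring closure has to engage a neopentyl 1,1-disubstituted alkene and form a tetrasubstituted alkene, so catalyst decay and alkene isomerisation may outrun cyclisation. The fallback forms the C4–C5 bond reductively; it sets out from 14 and returns at 16. SmI2-mediated intramolecular pinacol coupling of the two ketones gives the cis-4,5-diol F7. 1,1′-Thiocarbonyldiimidazole converts it into the cyclic thionocarbonate F8, and Corey–Winter elimination with 1,3-dimethyl-2-phenyl-1,3,2-diazaphospholidine gives alkene 16.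

Step 16. Protic acid may ionise the tertiary alcohols or trigger pinacol-type rearrangement of the 4,5-diol, the adduct may lose HBr again on handling, and the C7 hydroxyl may add to the enone in competition with bromide. The fallback avoids acid; it sets out from 25 and returns at 27. Copper-catalysed conjugate borylation (CuCl, NaOt-Bu, bis(pinacolato)diboron, MeOH) should place boron on C14 on the face of the C11 methyl, giving the β-boryl ketone F9. Zn(BH4)2 reduction gives the boryl tetraol F10. Formation of the boronate complex with 3,5-bis(trifluoromethyl)phenyllithium and treatment with N-bromosuccinimide then replaces boron by bromine with inversion, giving 27.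

**Further compounds**

F1 | step 15 | (S)-4-methylpent-3-en-2-ol | C[C@H](O)C=C(C)C
F2 | step 15 | (S)-4-methylpent-3-en-2-yl propanoate | CCC(=O)O[C@@H](C)C=C(C)C
F3 | step 15 | (S)-4-methylpent-3-en-2-yl 2-(1β-bromo-4β,5α,7α-trihydroxy-4α,10β-dimethyl-trans-decalin-7β-yl)propanoate (C11 epimers) | CC([C@]1(O)CC[C@@]2(C)[C@H](Br)CC[C@](C)(O)[C@]2(O)C1)C(=O)O[C@@H](C)C=C(C)C
F4 | step 15 | (E)-2-(1β-bromo-4β,5α,7α-trihydroxy-4α,10β-dimethyl-trans-decalin-7β-yl)-2,3,3-trimethylhex-4-enoic acid, target configuration at C11 | C/C=C/C(C)(C)[C@@](C)(C(=O)O)[C@]1(O)CC[C@@]2(C)[C@H](Br)CC[C@](C)(O)[C@]2(O)C1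
F5 | step 15 | (E)-3-(1β-bromo-4β,5α,7α-trihydroxy-4α,10β-dimethyl-trans-decalin-7β-yl)-3,4,4-trimethylhept-5-en-2-one | C/C=C/C(C)(C)[C@@](C)(C(C)=O)[C@]1(O)CC[C@@]2(C)[C@H](Br)CC[C@](C)(O)[C@]2(O)C1
F6 | step 15 | 3-(1β-bromo-4β,5α,7α-trihydroxy-4α,10β-dimethyl-trans-decalin-7β-yl)-2,2,3-trimethyl-4-oxopentanal | O=CC(C)(C)[C@@](C)(C(C)=O)[C@]1(O)CC[C@@]2(C)[C@H](Br)CC[C@](C)(O)[C@]2(O)C1
F7 | step 9 | 1β-bromo-7α-[(tert-butyldimethylsilyl)oxy]-4,10β-dimethyldecalin-4,5-diol (cis diol) | CC1(O)CC[C@@H](Br)[C@]2(C)CC[C@H](O[Si](C)(C)C(C)(C)C)CC12O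
F8 | step 9 | cyclic 4,5-thionocarbonate of F7 | CC12CC[C@@H](Br)[C@]3(C)CC[C@H](O[Si](C)(C)C(C)(C)C)CC13OC(=S)O2
F9 | step 16 | 5-(1β-bromo-4β,5α,7α-trihydroxy-4α,10β-dimethyl-trans-decalin-7β-yl)-4,4,5-trimethyl-3-(4,4,5,5-tetramethyl-1,3,2-dioxaborolan-2-yl)cyclopentan-1-one, boron cis to the C11 methyl | CC1(C)[C@H](B2OC(C)(C)C(C)(C)O2)CC(=O)[C@@]1(C)[C@]1(O)CC[C@@]2(C)[C@H](Br)CC[C@](C)(O)[C@]2(O)C1
F10 | step 16 | C12 alcohol of F9 (hydroxyl cis to the decalin) | CC1(C)[C@H](B2OC(C)(C)C(C)(C)O2)C[C@@H](O)[C@@]1(C)[C@]1(O)CC[C@@]2(C)[C@H](Br)CC[C@](C)(O)[C@]2(O)C1
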